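**Strategy**

Germacrane numbering is used. Everything rests on the C6–C7 disconnection of the ten-membered carbocycle (C1–C10), made on a lactone that is already in place. The C6 carbinol, C7 and the exocyclic C11=C13 methylene of the α-methylene-γ-butyrolactone ring form a homoallylic alcohol, the retron of an SE2′ allylation. The precursor is therefore an open chain: a (4E)-enal (C6) tied through C9 to an endocyclic 3-(bromomethyl)butenolide (C7=C11, C13–Br). Chromium(II) closes the carbocycle, sets C6 and C7 under control of C8, and pushes the double bond out of the lactone ring in one operation. C8 and C3 come from reagent-controlled additions, both esters from one acid.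

Key step: step 15

Remark (numbering): C1=C10(C14H3), C2H2, C3–O, C4(C15H2–O)=C5, C6–O, C7, C8–O(lactone), C9H2, C11=C13H2, C12=O. These locants are also used for the open-chain compounds.

Assumption: the antipodes of the two chiral controllers (TRIP acid in step 1, oxazoline–sulfonamide in step 8) are written for the facial sense expected by analogy. Both antipodes are available, so a reversed sense would only change the antipode used.

Assumption: the 2-methylbutanoyl groups are (R) as drawn, and (R)-2-methylbutanoic acid is bought as the single enantiomer.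

**Route**

Step 1
Reactants: 1 acrolein; 2 allenylboronic acid pinacol ester
Product: 3 (S)-hex-1-en-5-yn-3-ol
Conditions: (S)-TRIP (5 mol %), 4 Å MS, toluene, −20 °C; aq. work-up
Reagents that add atoms: none
Why: Chiral-phosphoric-acid-catalysed asymmetric propargylation (SE2′ allenylboration through a closed six-membered transition state), in which the (S)-acid should expose the Si face of acrolein and so set C8 as (S).

Step 2
Reactants: 3 (S)-hex-1-en-5-yn-3-ol
Product: 4 (S)-triethyl(hex-1-en-5-yn-3-yloxy)silane
Conditions: TESCl, imidazole, CH2Cl2, 0 °C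
Reagents that add atoms: chlorotriethylsilane, CC[Si](Cl)(CC)CC
Why: Routine silyl ether formation at the only hydroxyl; TES survives AlMe3, n-BuLi, Cr(II) and TBSOTf, is later cleaved faster than a hindered secondary TBS ether, and C8 is untouched.

Step 3
Reactants: 4 (S)-triethyl(hex-1-en-5-yn-3-yloxy)silane
Product: 7 (3E,6S)-4-methyl-6-[(triethylsilyl)oxy]octa-3,7-dien-1-ol, via alkenyldimethylalane 5 (not isolated), via lithium alkenylalanate 6 (not isolated)
Conditions: AlMe3, Cp2ZrCl2 (25 mol %), CH2Cl2, 0 °C to rt; evaporate; n-BuLi, hexane/THF, −78 to 0 °C; ethylene oxide, 0 °C; aq. Rochelle salt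
Reagents that add atoms: trimethylaluminium, C[Al](C)C; ethylene oxide, C1CO1
Why: Negishi Zr-catalysed syn-carboalumination puts CH3 on C10 and Al on C1 of the terminal alkyne (much faster than the vinyl group) and so fixes the 1(10)E geometry, and the derived alanate opens ethylene oxide with retention at C1 to add C2 and C3.

Step 4
Reactants: 7 (3E,6S)-4-methyl-6-[(triethylsilyl)oxy]octa-3,7-dien-1-ol
Product: 8 (3E,6S)-4-methyl-6-[(triethylsilyl)oxy]octa-3,7-dienal
Conditions: DMP, pyridine, CH2Cl2, 0 °C; used at once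
Reagents that add atoms: none
Why: Buffered Dess–Martin oxidation should give the β,γ-unsaturated aldehyde without moving the C1=C10 double bond into conjugation.

Step 5
Reactants: 9 but-2-yne-1,4-diol
Product: 10 (E)-2-(tributylstannyl)but-2-ene-1,4-diol
Conditions: Bu3SnH, PdCl2(PPh3)2 (1 mol %), THF, 0 °C to rt
Reagents that add atoms: tributyltin hydride, CCCC[SnH](CCCC)CCCC
Why: Pd-catalysed syn-hydrostannation of a symmetrical alkyne raises no regiochemical question and places C15 and C6 cis on the future C4=C5 bond.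

Step 6
Reactants: 10 (E)-2-(tributylstannyl)but-2-ene-1,4-diol
Product: 11 (E)-4-[(tert-butyldimethylsilyl)oxy]-2-(tributylstannyl)but-2-en-1-ol
Conditions: TBSCl (1.0 equiv), imidazole, CH2Cl2/DMF, −20 °C
Reagents that add atoms: tert-butyldimethylsilyl chloride, CC(C)(C)[Si](C)(C)Cl
Why: Sterically controlled monosilylation, since the C15 hydroxyl sits next to the carbon that bears the bulky Bu3Sn group and the bulky chlorosilane should take the remote C6 hydroxyl.

Step 7
Reactants: 11 (E)-4-[(tert-butyldimethylsilyl)oxy]-2-(tributylstannyl)but-2-en-1-ol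
Product: 12 (E)-4-[(tert-butyldimethylsilyl)oxy]-2-iodobut-2-en-1-ol
Conditions: I2, CH2Cl2, 0 °C
Reagents that add atoms: iodine, II
Why: Iododestannylation at the sp2 carbon proceeds with retention, so iodine on C4 stays trans to C6.

Step 8
Reactants: 8 (3E,6S)-4-methyl-6-[(triethylsilyl)oxy]octa-3,7-dienal; 12 (E)-4-[(tert-butyldimethylsilyl)oxy]-2-iodobut-2-en-1-ol
Product: 14 (2E,3R,5E,8S)-2-{2-[(tert-butyldimethylsilyl)oxy]ethylidene}-6-methyl-8-[(triethylsilyl)oxy]deca-5,9-diene-1,3-diol, via alkenylchromium(III) species 13 (not isolated)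
Conditions: CrCl2 (4 equiv), NiCl2 (2 mol %), (S)-N-[2-(4-isopropyl-4,5-dihydrooxazol-2-yl)-6-methylphenyl]methanesulfonamide (4.4 equiv), Et3N (4.4 equiv), THF, rt
Reagents that add atoms: none
Why: Ligand-controlled asymmetric Nozaki–Hiyama–Kishi alkenylation, in which Ni inserts into C4–I with retention of the alkene geometry and the chiral Cr(III) complex should add to the Si face of the aldehyde to set C3 as (R); the C15 hydroxyl is left free because a β-hydroxyl, unlike a β-acyloxy group, is not lost from the alkenylmetal as an allene.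

Step 9
Reactants: 14 the 1,3-diol of step 8; 15 (R)-2-methylbutanoic acid
Product: 16 (2E,3R,5E,8S)-2-{2-[(tert-butyldimethylsilyl)oxy]ethylidene}-3-hydroxy-6-methyl-8-[(triethylsilyl)oxy]deca-5,9-dien-1-yl (2R)-2-methylbutanoate
Conditions: 15 (1.05 equiv), DCC, DMAP (10 mol %), CH2Cl2, −20 °C
Reagents that add atoms: none
Why: Steglich esterification under kinetic control, where the primary C15 hydroxyl reacts well ahead of the hindered secondary allylic C3 hydroxyl and the α-stereocentre of the acid is not enolised.

Step 10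
Reactants: 16 the C15 monoester
Product: 17 (2E,3R,5E,8S)-3-[(tert-butyldimethylsilyl)oxy]-2-{2-[(tert-butyldimethylsilyl)oxy]ethylidene}-6-methyl-8-[(triethylsilyl)oxy]deca-5,9-dien-1-yl (2R)-2-methylbutanoate
Conditions: TBSOTf, 2,6-lutidine, CH2Cl2, −78 °C
Reagents that add atoms: tert-butyldimethylsilyl triflate, CC(C)(C)[Si](C)(C)OS(=O)(=O)C(F)(F)F
Why: The silyl triflate is reactive enough for the hindered secondary allylic alcohol, and only the O–H bond is touched, so C3 keeps its configuration.

Step 11
Reactants: 17 the tris-silyl ether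
Product: 18 (2E,3R,5E,8S)-3-[(tert-butyldimethylsilyl)oxy]-8-hydroxy-2-(2-hydroxyethylidene)-6-methyldeca-5,9-dien-1-yl (2R)-2-methylbutanoate
Conditions: HF·pyridine, pyridine, THF, 0 °C
Reagents that add atoms: none
Why: Fluoride desilylation graded by steric hindrance, so the secondary TES ether (O8) and the primary allylic TBS ether (O6) should go well before the C3 TBS ether, which is flanked by the fully substituted C4.

Step 12
Reactants: 18 the 6,8-diol
Product: 19 (2E,3R,5E,8S)-3-[(tert-butyldimethylsilyl)oxy]-8-hydroxy-6-methyl-2-(2-oxoethylidene)deca-5,9-dien-1-yl (2R)-2-methylbutanoate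
Conditions: TEMPO (10 mol %), PhI(OAc)2, CH2Cl2, rt
Reagents that add atoms: none
Why: Oxoammonium oxidation is selective for the primary allylic C6 alcohol over the secondary C8 alcohol and gives the enal without E/Z isomerisation, while the C15 ester blocks lactol or furan formation.

Step 13
Reactants: 19 the hydroxy enal; 20 2-(bromomethyl)acrylic acid
Product: 21 (2E,3R,5E,8S)-8-{[2-(bromomethyl)acryloyl]oxy}-3-[(tert-butyldimethylsilyl)oxy]-6-methyl-2-(2-oxoethylidene)deca-5,9-dien-1-yl (2R)-2-methylbutanoate
Conditions: DCC, DMAP (5 mol %), CH2Cl2, 0 °C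
Reagents that add atoms: none
Why: Steglich esterification of the secondary allylic alcohol with retention at C8 brings in C11, C12, C13 and the bromine in one step, and little DMAP at low temperature keeps the allylic bromide from being quaternised.

Step 14
Reactants: 21 the 2-(bromomethyl)acrylate
Product: 22 (2E,3R,5E)-7-[(2S)-4-(bromomethyl)-5-oxo-2,5-dihydrofuran-2-yl]-3-[(tert-butyldimethylsilyl)oxy]-6-methyl-2-(2-oxoethylidene)hept-5-en-1-yl (2R)-2-methylbutanoate
Conditions: Hoveyda–Grubbs II (10 mol %), toluene (2 mM), 80 °C, Ar sparge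
Reagents that add atoms: none
Why: Ring-closing metathesis between the only monosubstituted olefin and the acrylate olefin closes the five-membered butenolide (C7=C11), while the two trisubstituted olefins are inert to the catalyst and C8 is untouched.

Step 15
Reactants: 22 the 3-(bromomethyl)butenolide enal
Product: 24 (3R,6R,7S,8S)-3-[(tert-butyldimethylsilyl)oxy]-6-hydroxy-15-{[(2R)-2-methylbutanoyl]oxy}germacra-1(10)E,4E,11(13)-trien-12,8-olide, via allylchromium(III) species 23 (not isolated)
Conditions: CrCl2 (10 equiv), 4 Å MS, degassed THF, rt, syringe-pump addition of 22 (final about 1 mM)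
Reagents that add atoms: none
Why: Two equivalents of Cr(II) reduce the activated allylic C13–Br bond of 22 to the allylchromium(III) 23, which adds through its γ-carbon C7 to the C6 aldehyde in a closed six-membered chair (SE2′), so that the C7=C11 bond leaves the lactone ring and becomes the exocyclic C11=C13 methylene. The closest known reaction types are the intramolecular Nozaki–Hiyama–Kishi allylation (macrocyclisation of ω-formyl allylic bromides) and the Cr- or Zn-mediated addition of 3-(bromomethyl)furan-2(5H)-ones to aldehydes. The ten-membered ring is closed by a 10-exo-trig addition to the C6=O group with C6–C7 as the new bond, and no other ring is formed. C7 is controlled by C8, because the aldehyde is delivered to the butenolide face opposite the C9 branch, which gives the trans-fused 7,8-lactone (H7 and H8 anti). C6 is controlled by the chair, because the ring-locked geometry of 23 (C8 trans to C13 across C7=C11, an E-crotyl analogue) with C5 equatorial gives the anti O6/C8 relation, that is (6R), and places C5 and C8 gauche as the closing chain requires. The step needs ring closure over oligomerisation and insertion into C–Br only: slow addition at high dilution and the two E double bonds that pre-fold the chain serve the first, the mildness of Cr(II) toward ester, silyl ether and enal C=C serves the second, and an O15-to-O6 acyl shift would be harmless since step 16 esterifies either free hydroxyl with the same acid.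

Step 16
Reactants: 24 the C6 alcohol; 15 (R)-2-methylbutanoic acid
Product: 25 (3R,6R,7R,8S)-3-[(tert-butyldimethylsilyl)oxy]-6,15-bis{[(2R)-2-methylbutanoyl]oxy}germacra-1(10)E,4E,11(13)-trien-12,8-olide
Conditions: 15 (3 equiv), DCC, DMAP, CH2Cl2, 0 °C to rt
Reagents that add atoms: none
Why: Steglich esterification of the secondary C6 alcohol with retention at C6 (the change of the C7 descriptor from S to R is only a change of CIP ranking).

Step 17
Reactants: 25 the silylated diester
Product: 26 (3R,6R,7R,8S)-3-hydroxy-6,15-bis{[(2R)-2-methylbutanoyl]oxy}germacra-1(10)E,4E,11(13)-trien-12,8-olide (CNP0164325.1)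
Conditions: HF·pyridine, pyridine, THF, 0 °C to rt
Reagents that add atoms: none
Why: Buffered fluoride cleavage of the last silyl ether avoids the basic conditions that would invite O15-to-O3 acyl shift, lactone migration or anionic oxy-Cope rearrangement of the 3-hydroxy-1,5-diene, and no stereocentre is touched.

**Compound list**

1 | acrolein | C=CC=O | starting material
2 | allenylboronic acid pinacol ester | C=C=CB1OC(C)(C)C(C)(C)O1 | starting material
3 | (S)-hex-1-en-5-yn-3-ol | C#CC[C@H](O)C=C | intermediate
4 | (S)-triethyl(hex-1-en-5-yn-3-yloxy)silane | C#CC[C@H](O[Si](CC)(CC)CC)C=C | intermediate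
5 | dimethyl{(1E,4S)-2-methyl-4-[(triethylsilyl)oxy]hexa-1,5-dien-1-yl}alane (not isolated) | C[Al](C)/C=C(C)/C[C@H](O[Si](CC)(CC)CC)C=C | intermediate
6 | lithium butyl(dimethyl){(1E,4S)-2-methyl-4-[(triethylsilyl)oxy]hexa-1,5-dien-1-yl}alanate (not isolated) | [Li+].CCCC[Al-](C)(C)/C=C(C)/C[C@H](O[Si](CC)(CC)CC)C=C | intermediate
7 | (3E,6S)-4-methyl-6-[(triethylsilyl)oxy]octa-3,7-dien-1-ol | OCC/C=C(C)/C[C@H](O[Si](CC)(CC)CC)C=C | intermediate
8 | (3E,6S)-4-methyl-6-[(triethylsilyl)oxy]octa-3,7-dienal | O=CC/C=C(C)/C[C@H](O[Si](CC)(CC)CC)C=C | intermediate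
9 | but-2-yne-1,4-diol | OCC#CCO | starting material
10 | (E)-2-(tributylstannyl)but-2-ene-1,4-diol | OC/C=C(\CO)[Sn](CCCC)(CCCC)CCCC | intermediate
11 | (E)-4-[(tert-butyldimethylsilyl)oxy]-2-(tributylstannyl)but-2-en-1-ol | CC(C)(C)[Si](C)(C)OC/C=C(\CO)[Sn](CCCC)(CCCC)CCCC | intermediate
12 | (E)-4-[(tert-butyldimethylsilyl)oxy]-2-iodobut-2-en-1-ol | CC(C)(C)[Si](C)(C)OC/C=C(\CO)I | intermediate
13 | alkenylchromium(III) species from 12, chiral ligand omitted (not isolated) | CC(C)(C)[Si](C)(C)OC/C=C(\CO)[Cr](Cl)Cl | intermediate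
14 | (2E,3R,5E,8S)-2-{2-[(tert-butyldimethylsilyl)oxy]ethylidene}-6-methyl-8-[(triethylsilyl)oxy]deca-5,9-diene-1,3-diol | C=C[C@@H](O[Si](CC)(CC)CC)C/C(C)=C/C[C@@H](O)/C(CO)=C/CO[Si](C)(C)C(C)(C)C | intermediate
15 | (R)-2-methylbutanoic acid | CC[C@@H](C)C(=O)O | starting material
16 | C15 mono-(2R)-2-methylbutanoate of 14 (3-OH free) | C=C[C@@H](O[Si](CC)(CC)CC)C/C(C)=C/C[C@@H](O)/C(COC(=O)[C@H](C)CC)=C/CO[Si](C)(C)C(C)(C)C | intermediate
17 | 3-O-TBS ether of 16 | C=C[C@@H](O[Si](CC)(CC)CC)C/C(C)=C/C[C@@H](O[Si](C)(C)C(C)(C)C)/C(COC(=O)[C@H](C)CC)=C/CO[Si](C)(C)C(C)(C)C | intermediate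
18 | (2E,3R,5E,8S)-3-[(tert-butyldimethylsilyl)oxy]-8-hydroxy-2-(2-hydroxyethylidene)-6-methyldeca-5,9-dien-1-yl (2R)-2-methylbutanoate | C=C[C@@H](O)C/C(C)=C/C[C@@H](O[Si](C)(C)C(C)(C)C)/C(COC(=O)[C@H](C)CC)=C/CO | intermediate
19 | (2E,3R,5E,8S)-3-[(tert-butyldimethylsilyl)oxy]-8-hydroxy-6-methyl-2-(2-oxoethylidene)deca-5,9-dien-1-yl (2R)-2-methylbutanoate | C=C[C@@H](O)C/C(C)=C/C[C@@H](O[Si](C)(C)C(C)(C)C)/C(COC(=O)[C@H](C)CC)=C/C=O | intermediate
20 | 2-(bromomethyl)acrylic acid | C=C(CBr)C(=O)O | starting material
21 | 8-O-[2-(bromomethyl)acryloyl] ester of 19 | C=C[C@@H](OC(=O)C(=C)CBr)C/C(C)=C/C[C@@H](O[Si](C)(C)C(C)(C)C)/C(COC(=O)[C@H](C)CC)=C/C=O | intermediate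
22 | (2E,3R,5E)-7-[(2S)-4-(bromomethyl)-5-oxo-2,5-dihydrofuran-2-yl]-3-[(tert-butyldimethylsilyl)oxy]-6-methyl-2-(2-oxoethylidene)hept-5-en-1-yl (2R)-2-methylbutanoate | O=C1O[C@@H](C/C(C)=C/C[C@@H](O[Si](C)(C)C(C)(C)C)/C(COC(=O)[C@H](C)CC)=C/C=O)C=C1CBr | intermediate
23 | allylchromium(III) species from 22 (not isolated) | O=C1O[C@@H](C/C(C)=C/C[C@@H](O[Si](C)(C)C(C)(C)C)/C(COC(=O)[C@H](C)CC)=C/C=O)C=C1C[Cr](Cl)Cl | intermediate
24 | (3R,6R,7S,8S)-3-[(tert-butyldimethylsilyl)oxy]-6-hydroxy-15-{[(2R)-2-methylbutanoyl]oxy}germacra-1(10)E,4E,11(13)-trien-12,8-olide | C=C1C(=O)O[C@H]2C/C(C)=C/C[C@@H](O[Si](C)(C)C(C)(C)C)/C(COC(=O)[C@H](C)CC)=C/[C@@H](O)[C@H]12 | intermediate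
25 | (3R,6R,7R,8S)-3-[(tert-butyldimethylsilyl)oxy]-6,15-bis{[(2R)-2-methylbutanoyl]oxy}germacra-1(10)E,4E,11(13)-trien-12,8-olide | C=C1C(=O)O[C@H]2C/C(C)=C/C[C@@H](O[Si](C)(C)C(C)(C)C)/C(COC(=O)[C@H](C)CC)=C/[C@@H](OC(=O)[C@H](C)CC)[C@H]12 | intermediate
26 | (3R,6R,7R,8S)-3-hydroxy-6,15-bis{[(2R)-2-methylbutanoyl]oxy}germacra-1(10)E,4E,11(13)-trien-12,8-olide (CNP0164325.1) | C=C1C(=O)O[C@H]2C/C(C)=C/C[C@@H](O)/C(COC(=O)[C@H](C)CC)=C/[C@@H](OC(=O)[C@H](C)CC)[C@H]12 | target

**Step count**

Total step count: 17.
Longest linear sequence: 14 (steps 1–4 and 8–17).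

**Steps most likely to fail**

1. **Step 15 (ring closure).**
   - What may go wrong: the allylchromium may be protonated or couple intermolecularly faster than the strained ten-membered ring closes. Excess Cr(II) may attack the γ-acyloxy enal. The chromium alkoxide may shift the lactone to O6.
   - Fallback: it leaves reductive Barbier chemistry for a preformed, isolable allylmetal. It sets out from 22 and comes back at 24.
   - Pd2(dba)3-catalysed borylation of the allylic bromide with B2pin2 (THF, rt to 40 °C) should give the 3-[(pinacolboryl)methyl]butenolide enal F1. This is a 2-(alkoxycarbonyl)allylboronate that is sluggish toward aldehydes at room temperature and can be purified.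
   - Sc(OTf)3 (10 mol %) in toluene at about 1 mM then triggers a type-I intramolecular allylboration through the same chair and the same butenolide face, without any reducing metal. Mild hydrolytic work-up of the borate gives 24.

2. **Step 8 (C3–C4 coupling).**
   - What may go wrong: facial selectivity at C3 may be poor because the free C15 hydroxyl disturbs the chiral chromium complex. Some base-induced conjugation of aldehyde 8 may also occur.
   - Fallback: it moves the stereocontrol from C–C bond formation to a ketone reduction. It sets out from 16 of insufficient purity at C3, as obtained from steps 8 and 9, and comes back at 16.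
   - Dess–Martin oxidation of the C3 alcohol should give the cross-conjugated C3 enone F2.
   - Corey–Bakshi–Shibata reduction with (S)-2-methyl-CBS-oxazaborolidine and catecholborane (toluene, −78 °C) follows. The alkenyl side (C4) acts as the large group and C2H2 as the small group, which should return 16 as the (3R) alcohol. Catecholborane leaves the terminal vinyl group alone.

3. **Step 14 (butenolide metathesis).**
   - What may go wrong: turnover may be slow at the electron-poor 1,1-disubstituted olefin, and the ruthenium carbene may decompose through the allylic bromide.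
   - Fallback: it takes the halide out of the metathesis substrate and brings C13 in at the alcohol level. It sets out from 19 and comes back at 22.
   - Commercial ethyl 2-(hydroxymethyl)acrylate is silylated (TBSCl, imidazole) to ethyl 2-{[(tert-butyldimethylsilyl)oxy]methyl}acrylate F3. Saponification (LiOH, THF/H2O) gives 2-{[(tert-butyldimethylsilyl)oxy]methyl}acrylic acid F4.
   - Steglich esterification of 19 with this acid gives the 8-O-acrylate F5. Ring-closing metathesis gives the 3-(silyloxymethyl)butenolide enal F6.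
   - HF·pyridine/pyridine at 0 °C frees only the primary alcohol to give the 3-(hydroxymethyl)butenolide enal F7. An Appel bromination (CBr4, PPh3, CH2Cl2, 0 °C) then gives 22.

**Further compounds**

F1 | step 15 | 3-[(pinacolboryl)methyl]butenolide enal (Bpin in place of Br in 22) | O=C1O[C@@H](C/C(C)=C/C[C@@H](O[Si](C)(C)C(C)(C)C)/C(COC(=O)[C@H](C)CC)=C/C=O)C=C1CB1OC(C)(C)C(C)(C)O1
F2 | step 8 | C3 enone (3-oxo analogue of 16) | C=C[C@@H](O[Si](CC)(CC)CC)C/C(C)=C/CC(=O)/C(COC(=O)[C@H](C)CC)=C/CO[Si](C)(C)C(C)(C)C
F3 | step 14 | ethyl 2-{[(tert-butyldimethylsilyl)oxy]methyl}acrylate | C=C(CO[Si](C)(C)C(C)(C)C)C(=O)OCC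
F4 | step 14 | 2-{[(tert-butyldimethylsilyl)oxy]methyl}acrylic acid | C=C(CO[Si](C)(C)C(C)(C)C)C(=O)O
F5 | step 14 | 8-O-(2-{[(tert-butyldimethylsilyl)oxy]methyl}acryloyl) ester of 19 | C=C[C@@H](OC(=O)C(=C)CO[Si](C)(C)C(C)(C)C)C/C(C)=C/C[C@@H](O[Si](C)(C)C(C)(C)C)/C(COC(=O)[C@H](C)CC)=C/C=O
F6 | step 14 | 3-(silyloxymethyl)butenolide enal (OTBS in place of Br in 22) | O=C1O[C@@H](C/C(C)=C/C[C@@H](O[Si](C)(C)C(C)(C)C)/C(COC(=O)[C@H](C)CC)=C/C=O)C=C1CO[Si](C)(C)C(C)(C)C
F7 | step 14 | 3-(hydroxymethyl)butenolide enal (OH in place of Br in 22) | O=C1O[C@@H](C/C(C)=C/C[C@@H](O[Si](C)(C)C(C)(C)C)/C(COC(=O)[C@H](C)CC)=C/C=O)C=C1CO
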